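**Numbering used throughout (fixed by the steps):** 1 2'-hydroxy-3',4'-dimethoxyacetophenone; 2 its dimethylamino enaminone; 3 7,8-dimethoxychromone; 4 2,3-dimethoxyphenol; 5 its tert-butyldimethylsilyl ether; 6 the 5-pinacolboryl derivative of 5 (not isolated); 7 the corresponding boronic acid; 8 the silyl-protected (2S)-flavanone; 9 the target.

**Remark:** 1, 4 and both enantiomers of the pyridine–oxazoline ligand t-BuPyOx [4-tert-butyl-2-(pyridin-2-yl)-4,5-dihydrooxazole] are taken to be commercially available.

## Analysis of the target

The target is a flavanone, (2S)-2-(3-hydroxy-4,5-dimethoxyphenyl)-7,8-dimethoxychroman-4-one. Ring A (C4a–C5–C6–C7–C8–C8a) carries methoxy groups at C7 and C8 and is fused to the dihydropyranone ring C (O1, C2, C3, C4=O); ring B (C1'–C6') sits on C2 and carries a free hydroxyl at C3' and methoxy groups at C4' and C5'. There is a single stereocentre, C2, of S configuration (priorities O1 > C1' > C3 > H); it is benzylic, bonded to O1 and β to the C4 carbonyl. This position makes it fragile: base removes a C3 proton and expels the O1 phenoxide (E1cB retro-oxa-Michael), and the open form recloses without facial control; the C4' methoxy group para to C1' also makes the C2–O1 bond ionisable under strong acid. The C3' hydroxyl is the only free phenol beside four methyl ethers and cannot be revealed by selective demethylation, so it must travel as a distinct group that comes off without base. Both arenes are 1,2,3-trioxygenated, and ring B is joined to C2 through C1', the one ring-B carbon flanked by two unsubstituted positions (C2' and C6'). The difficulty is therefore not size but creating C2 in high enantiomeric purity by a process that is not the reverse of its own racemisation pathway, and keeping it to the end. The feature that invites the key move is that C2 is at once the β-carbon of the C4 enone and the O1-bearing carbon of ring C, so that ring C without the C2–C1' bond is the flat pyranone ring of a chromone. An enantioselective conjugate arylation across C2=C3 would then form the C2–C1' bond, turn the flat ring into ring C and set C2 in one operation.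

## Retrosynthetic reasoning

**9 to 8 (O–Si at C3').** The last bond cut is the silyl ether on the C3' oxygen. A silyl group is chosen because it can be removed by fluoride in a weakly acidic medium, which avoids the phenoxide and enolate chemistry that would open ring C and racemise C2. The forward step only has to cleave O–Si and leave everything else alone.

**8 to 3 and 7 (C2–C1').** The bond between the stereocentre and ring B is cut. This divides the molecule into two achiral halves of similar size: the flat chromone 3, which already holds ring A, ring C and all their oxygens, and the ring-B boronic acid 7. The cut is made here and not at O1–C2 because the forward reaction is then a carbon–carbon bond formation under base-free catalysis by divalent palladium, which is not the reverse of the racemisation pathway. The forward step must add the aryl group to C2 only, on one face, and end by protonation at C3 rather than by β-hydride elimination.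

**7 to 5 via 6, and 5 to 4 (C1'–B, then O–Si).** The C–B bond of 7 is traced back to a C–H bond. In the silyl ether 5 the future C1' is the only ring carbon with hydrogen on both neighbours, so a sterically governed iridium-catalysed C–H borylation should find it without a halogen handle. Electrophilic halogenation could not do this, since it would go ortho or para to the oxygens. The pinacol boronate 6 is cleaved in the same flask to 7. Compound 5 comes from commercial 4 by silylation; the silyl group serves both as the directing bulk for borylation and as the protecting group in the key step.

**3 to 2 to 1 (O1–C2 and C2–C3 of the pyranone).** Chromone 3 is opened at O1–C2 to the enaminone 2, and 2 is cut at C2–C3 to the methyl ketone 1 plus a one-carbon amide acetal. Ring A with its three contiguous oxygens is bought in 1, not built. The forward steps are a condensation and an acid-promoted addition–elimination.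

## Alternatives that were turned down

**Alternative 1:** Disconnection of the O1–C2 bond of ring C, the textbook route. The precursor is the 2'-hydroxychalcone A1, which an aldol condensation of 1 at the future C2–C3 bond would supply. The forward key step is a catalytic enantioselective 6-endo-trig oxa-Michael addition of the C2' phenol of A1 to the β-carbon. It was turned down for these reasons:
- The cyclisation is the microscopic reverse of the racemisation pathway of the product. Under the basic or bifunctional catalysts it needs, open and closed forms equilibrate, so enantiopurity depends on the catalysed closure outrunning an achiral background reaction.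
- The β-carbon of A1 is deactivated by the para-methoxy group of ring B.
- The reliably selective variants need an extra activating ester at the α-carbon, which must be installed and later removed by decarboxylation.
- The C3' phenol must be protected against the hydroxide of the condensation.
- The route ends up longer than the chosen one, and its stereo-defining step adds no skeletal bond.

**Alternative 2:** Disconnection of O1–C2 and C3–C4 together. An inverse-demand hetero-Diels–Alder reaction between the ring-A ortho-quinone methide A2 (heterodiene O1=C8a–C4a=C4) and the ring-B styrene A3 would close ring C and give the flavan A4; benzylic oxidation at C4 would follow. It was turned down for these reasons: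
- The cycloaddition delivers C4 as CH2. The later oxidation would have to take a C4–H in preference to the C2–H, which is benzylic to the more electron-rich ring B and also α to oxygen. Hydride- or hydrogen-abstracting oxidants should prefer C2 and destroy the stereocentre.
- A2 has no substituent on the methide carbon, so it is short-lived, prone to dimerise and offers a chiral acid little handle for facial control at C2.
- A3 needs its own synthesis, and the sequence is at least three steps longer.

**Alternative 3:** Disconnection of O1–C2 as an SN2 etherification. The precursor is the (R)-configured β-hydroxy ketone A5, from an asymmetric aldol reaction. The forward key step is an intramolecular Mitsunobu reaction in which the C2' phenol displaces the activated benzylic hydroxyl with inversion to give 8. It was turned down for these reasons: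
- The activated carbinol is β to a ketone and benzylic to a para-methoxy arene. E1cB elimination to an open-chain enone and SN1 ionisation both compete with clean inversion, and both lead to racemic material.
- Making A5 requires an enantioselective acetate-type aldol of a methyl ketone whose ortho phenol must be masked and unmasked, usually with a stoichiometric chiral reagent.
- The step count roughly doubles, and stereocentre formation and ring closure are spread over two separate fragile steps.

Key step: step 5

## Route

Step 1
Reactants: 1 1-(2-hydroxy-3,4-dimethoxyphenyl)ethan-1-one
Product: 2 (E)-3-(dimethylamino)-1-(2-hydroxy-3,4-dimethoxyphenyl)prop-2-en-1-one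
Conditions: Me2NCH(OMe)2 (1.5 equiv), toluene, 100 °C
Reagents that add atoms: N,N-dimethylformamide dimethyl acetal, COC(OC)N(C)C
Why: Condensation of the acidic methyl ketone with the amide acetal (enaminone formation) is the standard first stage of chromone synthesis from 2-hydroxyacetophenones; the hydrogen-bonded C2' hydroxyl should not be alkylated at this temperature and the E-enaminone is the thermodynamic product.

Step 2
Reactants: 2 (E)-3-(dimethylamino)-1-(2-hydroxy-3,4-dimethoxyphenyl)prop-2-en-1-one
Product: 3 7,8-dimethoxy-4H-chromen-4-one
Conditions: conc. HCl, CH2Cl2, 40 °C
Reagents that add atoms: none
Why: Acid promotes 6-endo addition of the phenolic oxygen to the iminium-activated β-carbon followed by loss of dimethylamine (addition–elimination cyclisation), which gives the pyranone ring irreversibly; the methyl ethers are inert to these conditions.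

Step 3
Reactants: 4 2,3-dimethoxyphenol
Product: 5 tert-butyl(2,3-dimethoxyphenoxy)dimethylsilane
Conditions: TBSCl, imidazole, DMF, 0 °C to rt
Reagents that add atoms: tert-butyldimethylsilyl chloride, CC(C)(C)[Si](C)(C)Cl
Why: Standard silylation of a phenol; the silyl ether has no aryl C–H of its own, tolerates iridium-catalysed borylation, buffered periodate and the weakly acidic key step, and can later be removed without base.

Step 4
Reactants: 5 tert-butyl(2,3-dimethoxyphenoxy)dimethylsilane
Product: 7 [3-(tert-butyldimethylsilyloxy)-4,5-dimethoxyphenyl]boronic acid, via pinacol boronate 6 (not isolated)
Conditions: [Ir(OMe)(cod)]2 (1.5 mol %), 4,4'-di-tert-butyl-2,2'-bipyridine (3 mol %), B2pin2 (1.0 equiv), THF, 80 °C; evaporate; then NaIO4, NH4OAc, acetone–H2O, rt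
Reagents that add atoms: bis(pinacolato)diboron, CC1(C)OB(OC1(C)C)B1OC(C)(C)C(C)(C)O1; water, O
Why: Iridium-catalysed aromatic C–H borylation is sterically controlled and avoids positions ortho to substituents, so of the three ring C–H bonds of 5 only the one flanked by two hydrogens (the future C1') should react. Periodate then cleaves the released pinacol oxidatively and so drives hydrolysis of 6 to the boronic acid in the same flask, under buffered conditions that spare the silyl ether.

Step 5
Reactants: 3 7,8-dimethoxy-4H-chromen-4-one; 7 [3-(tert-butyldimethylsilyloxy)-4,5-dimethoxyphenyl]boronic acid
Product: 8 (2S)-2-[3-(tert-butyldimethylsilyloxy)-4,5-dimethoxyphenyl]-7,8-dimethoxychroman-4-one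
Conditions: 7 (2 equiv), Pd(OCOCF3)2 (5 mol %), (R)-t-BuPyOx (6 mol %), NH4PF6 (30 mol %), H2O (5 equiv), ClCH2CH2Cl, 60 °C
Reagents that add atoms: none
Why: Transmetalation of 7 to the cationic divalent palladium–pyridine-oxazoline complex gives an aryl–palladium species that binds the C2=C3 bond of 3 and inserts it in a syn fashion, aryl to C2 and palladium to C3; the resulting palladium enolate is protonated by water, which releases 8 and returns divalent palladium with no redox change. The closest known reaction type is the enantioselective conjugate addition of arylboronic acids to chromones and cyclic enones catalysed by divalent palladium with pyridine–oxazoline ligands. No ring is closed: the step joins the two halves through the C2–C1' bond and converts the flat pyranone ring of 3 into the dihydropyranone ring C. C2 is the only new stereocentre and is set in the insertion, where the tert-butyl group of the oxazoline disfavours one orientation of the bound chromone; transposing the facial model accepted for 3-substituted cyclohexenones with this ligand class, the (R)-ligand should deliver the aryl group to the face that gives the (2S) configuration. Regioselectivity is secured by the substrate, since C2 is both the β-carbon of the enone and the oxygen-bearing carbon of an enol ether, so both polarisations direct the aryl group there. After syn insertion the C2–H lies anti to palladium, so β-hydride elimination to the flavone is disfavoured and protonation should win. The medium is base-free and only weakly acidic, so the retro-oxa-Michael pathway that would racemise C2 is not open and the aryl silyl ether should survive. The boronic acid has no ortho substituent, so transmetalation is unhindered, and an excess covers losses by protodeboronation.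

Step 6
Reactants: 8 (2S)-2-[3-(tert-butyldimethylsilyloxy)-4,5-dimethoxyphenyl]-7,8-dimethoxychroman-4-one
Product: 9 (2S)-2-(3-hydroxy-4,5-dimethoxyphenyl)-7,8-dimethoxychroman-4-one
Conditions: KHF2 (2 equiv), MeOH, rt
Reagents that add atoms: none
Why: Bifluoride cleaves phenolic tert-butyldimethylsilyl ethers at room temperature in a weakly acidic medium (fluoride-mediated desilylation), so no phenoxide or enolate is formed and the base-sensitive C2 stereocentre and ring C should be untouched; the four methyl ethers are inert.

## Compound list

1 | 1-(2-hydroxy-3,4-dimethoxyphenyl)ethan-1-one | CC(=O)c1ccc(OC)c(OC)c1O | starting material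
2 | (E)-3-(dimethylamino)-1-(2-hydroxy-3,4-dimethoxyphenyl)prop-2-en-1-one | CN(C)/C=C/C(=O)c1ccc(OC)c(OC)c1O | intermediate
3 | 7,8-dimethoxy-4H-chromen-4-one | COc1ccc2c(=O)ccoc2c1OC | intermediate
4 | 2,3-dimethoxyphenol | COc1cccc(O)c1OC | starting material
5 | tert-butyl(2,3-dimethoxyphenoxy)dimethylsilane | COc1cccc(O[Si](C)(C)C(C)(C)C)c1OC | intermediate
6 | pinacol boronate 2-[3-(tert-butyldimethylsilyloxy)-4,5-dimethoxyphenyl]-4,4,5,5-tetramethyl-1,3,2-dioxaborolane | COc1cc(B2OC(C)(C)C(C)(C)O2)cc(O[Si](C)(C)C(C)(C)C)c1OC | intermediate
7 | [3-(tert-butyldimethylsilyloxy)-4,5-dimethoxyphenyl]boronic acid | COc1cc(B(O)O)cc(O[Si](C)(C)C(C)(C)C)c1OC | intermediate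
8 | (2S)-2-[3-(tert-butyldimethylsilyloxy)-4,5-dimethoxyphenyl]-7,8-dimethoxychroman-4-one | COc1cc([C@@H]2CC(=O)c3ccc(OC)c(OC)c3O2)cc(O[Si](C)(C)C(C)(C)C)c1OC | intermediate
9 | (2S)-2-(3-hydroxy-4,5-dimethoxyphenyl)-7,8-dimethoxychroman-4-one | COc1cc([C@@H]2CC(=O)c3ccc(OC)c(OC)c3O2)cc(O)c1OC | target

## Step count and risk

Total step count: 6. Longest linear sequence: 4 steps (4 to 5 to 7 to 8 to 9; the branch 1 to 2 to 3 to 8 to 9 is equally long).

**Step 5 (key step).** Three things may go wrong.
- Migratory insertion into the C2=C3 bond of 3 may be slow, because the C7 methoxy group donates through C4a into the carbonyl and makes the acceptor a vinylogous ester. Protodeboronation and oxidative homocoupling of the electron-rich boronic acid could then consume the nucleophile.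
- Facial discrimination may be insufficient, or its sense opposite to the one transposed from cyclohexenones. In the latter case the antipodal ligand is simply used.
- The silyl group may be partly lost to adventitious acid. This is harmless, as it leads on to 9.

Fallback, changing the way the stereocentre is obtained: set out from 3 and 7 and carry out the conjugate addition with the achiral, more robust combination Pd(OCOCF3)2/2,2'-bipyridine in aqueous acetic acid–THF at 60 °C. This should give the racemic silyl-protected flavanone F1. F1 is then resolved kinetically by asymmetric transfer hydrogenation with RhCl(Cp*)[(R,R)-TsDPEN] and HCO2H/Et3N in EtOAc at rt, stopped near half conversion. The (2R)-enantiomer should be reduced to the cis-(2R,4R)-flavan-4-ol F2, which is removed by chromatography. The slow-reacting (2S)-ketone is left and is 8, where the fallback rejoins the route, at the cost of at most half of the material.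

**Step 4.** Borylation may occur in part ortho to the C3 methoxy group of 5 or twice. Oxidative cleavage of the pinacol ester may stay incomplete. Boroxine formation or partial desilylation may complicate purification of the free boronic acid. Fallback, changing how the pinacol ester is handled: stop after the borylation stage and isolate 6 by chromatography. Treat 6 with diethanolamine in Et2O at rt, so that the crystalline diethanolamine boronate F3 precipitates and isomeric or pinacol-containing material stays in solution. Brief two-phase hydrolysis of F3 with dilute aqueous HCl and Et2O should give 7, where the route is rejoined.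

**Step 6.** If the fluoride source behaves as a base, deprotonation at C3 and retro-oxa-Michael opening of ring C followed by unselective reclosure would erode the enantiomeric purity; incomplete desilylation is the lesser concern. Fallback, moving the deprotection in front of the stereocentre: set out from 7 and remove the silyl group with 1 M aqueous HCl in THF at rt to give (3-hydroxy-4,5-dimethoxyphenyl)boronic acid F4. Use F4 in the conjugate addition to 3 under the conditions of step 5, which run in the presence of water and should tolerate a free phenol. This gives 9 directly, so no operation follows the creation of C2.

## Further compounds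

F1 | step 5 | racemic 2-[3-(tert-butyldimethylsilyloxy)-4,5-dimethoxyphenyl]-7,8-dimethoxychroman-4-one | COc1cc(C2CC(=O)c3ccc(OC)c(OC)c3O2)cc(O[Si](C)(C)C(C)(C)C)c1OC
F2 | step 5 | (2R,4R)-2-[3-(tert-butyldimethylsilyloxy)-4,5-dimethoxyphenyl]-7,8-dimethoxychroman-4-ol | COc1cc([C@H]2C[C@@H](O)c3ccc(OC)c(OC)c3O2)cc(O[Si](C)(C)C(C)(C)C)c1OC
F3 | step 4 | 2-[3-(tert-butyldimethylsilyloxy)-4,5-dimethoxyphenyl]-1,3,6,2-dioxazaborocane (diethanolamine boronate) | COc1cc(B2OCCNCCO2)cc(O[Si](C)(C)C(C)(C)C)c1OC
F4 | step 6 | (3-hydroxy-4,5-dimethoxyphenyl)boronic acid | COc1cc(B(O)O)cc(O)c1OC
A1 | alternative 1 | (E)-1-(2-hydroxy-3,4-dimethoxyphenyl)-3-(3-hydroxy-4,5-dimethoxyphenyl)prop-2-en-1-one | COc1cc(/C=C/C(=O)c2ccc(OC)c(OC)c2O)cc(O)c1OC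
A2 | alternative 2 | 2,3-dimethoxy-6-methylidenecyclohexa-2,4-dien-1-one | C=C1C=CC(OC)=C(OC)C1=O
A3 | alternative 2 | 5-ethenyl-2,3-dimethoxyphenol | C=Cc1cc(O)c(OC)c(OC)c1
A4 | alternative 2 | (2S)-2-(3-hydroxy-4,5-dimethoxyphenyl)-7,8-dimethoxychromane | COc1cc([C@@H]2CCc3ccc(OC)c(OC)c3O2)cc(O)c1OC
A5 | alternative 3 | (3R)-3-[3-(tert-butyldimethylsilyloxy)-4,5-dimethoxyphenyl]-3-hydroxy-1-(2-hydroxy-3,4-dimethoxyphenyl)propan-1-one | COc1cc([C@H](O)CC(=O)c2ccc(OC)c(OC)c2O)cc(O[Si](C)(C)C(C)(C)C)c1OC
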